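## Retrosynthetic overview

- The 7S carbinol is set last, by Felkin–Anh hydride reduction of an aryl ketone. That ketone comes from a tetrahydrofuran-3-carbaldehyde and a lithiated, silyl-protected syringyl unit (addition, then oxidation). Both phenols travel as silyl ethers and are freed by fluoride.
- Key disconnection: the C3–C4 bond of the tetrahydrofuran (lignan C8–C8′). It opens the only non-aromatic ring to an achiral, acyclic ether-aldehyde. Forward, an enantioselective 5-exo radical-cation cyclisation (enamine + photoredox + hydrogen-atom-transfer catalysis) closes the ring and sets C3 and C4.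
- Enabling feature: C3 is α to the exocyclic carbinol carbon, so at the aldehyde level it is an enamine α-carbon. C4 is the styrene carbon two bonds from the guaiacyl ring. The C2–O1–C5 ether holds them in a 1,5 relationship. Both carbons are nucleophilic; one-electron oxidation of the enamine reverses the polarity of C3.
- The ether-aldehyde comes from the corresponding nitrile, assembled by cross-metathesis of silyl-protected 4-vinylguaiacol with 3-(allyloxy)propanenitrile.
- Ring order: both benzene rings are purchased; the tetrahydrofuran is the only ring formed and the last closed, in step 4.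

Key step: step 4

Assumption: the imidazolidinone catalyst is taken to shield its E-enamine in the sense of the accepted model for this catalyst family, which is why the (2R,5R) enantiomer is specified. Should the opposite sense be found, the (2S,5S) enantiomer is used and nothing else changes.

## Route

Step 1
Reactants: 1 2-methoxy-4-vinylphenol
Product: 2 triisopropyl(2-methoxy-4-vinylphenoxy)silane
Conditions: i-Pr3SiCl (1.1 equiv), imidazole (2.2 equiv), DMF, 0 °C to rt
Reagents that add atoms: triisopropylsilyl chloride, CC(C)[Si](Cl)(C(C)C)C(C)C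
Why: Imidazole-promoted silylation of a phenol; the bulky triisopropylsilyl ether should tolerate the hydride, photoredox and organolithium steps ahead and is cleaved by fluoride at the end.

Step 2
Reactants: 2 triisopropyl(2-methoxy-4-vinylphenoxy)silane, 3 3-(allyloxy)propanenitrile
Product: 4 3-{[(2E)-3-{3-methoxy-4-[(triisopropylsilyl)oxy]phenyl}prop-2-en-1-yl]oxy}propanenitrile
Conditions: second-generation Grubbs catalyst (H2IMes)(PCy3)Cl2Ru=CHPh (5 mol %), 3 (3 equiv), 1,4-benzoquinone (10 mol %), CH2Cl2, 40 °C
Reagents that add atoms: none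
Why: Olefin cross-metathesis of a styrene with an excess of a terminal allyl ether, driven by loss of ethylene, should give the E-alkene under thermodynamic control, with benzoquinone suppressing double-bond migration by ruthenium hydrides.

Step 3
Reactants: 4 3-{[(2E)-3-{3-methoxy-4-[(triisopropylsilyl)oxy]phenyl}prop-2-en-1-yl]oxy}propanenitrile
Product: 6 3-{[(2E)-3-{3-methoxy-4-[(triisopropylsilyl)oxy]phenyl}prop-2-en-1-yl]oxy}propanal, via N-aluminoimine 5 (not isolated)
Conditions: i-Bu2AlH (1.2 equiv), toluene, −78 °C; then EtOAc, aq. potassium sodium tartrate (KNaC4H4O6), 0 °C to rt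
Reagents that add atoms: water, O
Why: Partial reduction of a nitrile by i-Bu2AlH stops at the N-aluminoimine, and near-neutral hydrolysis releases the aldehyde without the acid or base that would trigger β-elimination of the cinnamyl alkoxide.

Step 4
Reactants: 6 3-{[(2E)-3-{3-methoxy-4-[(triisopropylsilyl)oxy]phenyl}prop-2-en-1-yl]oxy}propanal
Product: 8 (3R,4R)-4-{3-methoxy-4-[(triisopropylsilyl)oxy]benzyl}tetrahydrofuran-3-carbaldehyde, via enamine 7 (not isolated)
Conditions: (2R,5R)-5-benzyl-2-tert-butyl-3-methylimidazolidin-4-one·CF3CO2H (20 mol %), [Ir(Fmppy)2(dtbbpy)]PF6 (1 mol %; Fmppy = cyclometalated 2-(4-fluorophenyl)-4-methylpyridine, dtbbpy = 4,4′-di-tert-butyl-2,2′-bipyridine), 2,4,6-triisopropylbenzenethiol (10 mol %), H2O (3 equiv), DME, blue LEDs, 0 °C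
Reagents that add atoms: none
Why: Condensation of 6 with the imidazolidinone gives E-enamine 7, which the photoexcited trivalent iridium complex oxidises by one electron to a 3π-electron enaminyl radical cation, so that the normally nucleophilic α-carbon becomes an electrophilic radical and can bond to the equally nucleophilic styrene carbon; hydrogen-atom transfer from the thiol to the resulting benzylic radical and iminium hydrolysis then release 8, while divalent iridium reduces the thiyl radical and closes both cycles. The closest known reaction type is the enantioselective intramolecular α-alkylation of aldehydes with simple olefins by merged photoredox, enamine and hydrogen-atom-transfer catalysis. The tetrahydrofuran closes in the 5-exo-trig mode by formation of the C3–C4 bond. C3 is controlled by the catalyst, whose benzyl group covers one face of the E-enaminyl radical cation so that the alkene adds to the face giving 3R (the Si face of the α-carbon), and C4 is controlled relative to C3 by a chair-like transition state with the E-styryl unit and the iminium substituent pseudo-equatorial, which gives the trans ring. The step needs oxidation of the enamine in preference to the silyloxy-methoxy-styrene (secured by the lower oxidation potential of the enamine and the moderate excited-state potential of the photocatalyst), 5-exo over 6-endo closure (secured by benzylic stabilisation of the 5-exo radical), and survival of the β-alkoxy aldehyde (secured by the acidic amine salt and low temperature, which disfavour loss of the cinnamyl alkoxide).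

Step 5
Reactants: 9 4-bromo-2,6-dimethoxyphenol
Product: 10 (4-bromo-2,6-dimethoxyphenoxy)(tert-butyl)dimethylsilane
Conditions: t-BuMe2SiCl (1.2 equiv), imidazole (2.5 equiv), DMF, rt
Reagents that add atoms: tert-butyldimethylsilyl chloride, CC(C)(C)[Si](C)(C)Cl
Why: Imidazole-promoted silylation masks the acidic phenol for the bromine–lithium exchange, and the silyl ether is removed together with the triisopropylsilyl group in the last step.

Step 6
Reactants: 10 (4-bromo-2,6-dimethoxyphenoxy)(tert-butyl)dimethylsilane, 8 (3R,4R)-4-{3-methoxy-4-[(triisopropylsilyl)oxy]benzyl}tetrahydrofuran-3-carbaldehyde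
Product: 12 {4-[(tert-butyldimethylsilyl)oxy]-3,5-dimethoxyphenyl}[(3R,4R)-4-{3-methoxy-4-[(triisopropylsilyl)oxy]benzyl}tetrahydrofuran-3-yl]methanol as a mixture of carbinol epimers, via aryllithium 11 (not isolated)
Conditions: 10 (1.3 equiv), n-BuLi (1.25 equiv), THF, −78 °C; then 8, −78 °C; then H2O
Reagents that add atoms: none
Why: Bromine–lithium exchange and 1,2-addition of the aryllithium to the aldehyde form the C7–aryl bond; Felkin–Anh addition is expected to favour the 7R epimer, so no selectivity is sought and both epimers converge on ketone 13 in step 7.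

Step 7
Reactants: 12 {4-[(tert-butyldimethylsilyl)oxy]-3,5-dimethoxyphenyl}[(3R,4R)-4-{3-methoxy-4-[(triisopropylsilyl)oxy]benzyl}tetrahydrofuran-3-yl]methanol (epimer mixture)
Product: 13 {4-[(tert-butyldimethylsilyl)oxy]-3,5-dimethoxyphenyl}[(3R,4R)-4-{3-methoxy-4-[(triisopropylsilyl)oxy]benzyl}tetrahydrofuran-3-yl]methanone
Conditions: Dess–Martin periodinane (1.3 equiv), CH2Cl2, 0 °C to rt
Reagents that add atoms: none
Why: Dess–Martin oxidation of a secondary benzylic alcohol merges both carbinol epimers into one aryl ketone, and the α-centre C3, should it enolise, returns to the more stable trans arrangement.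

Step 8
Reactants: 13 {4-[(tert-butyldimethylsilyl)oxy]-3,5-dimethoxyphenyl}[(3R,4R)-4-{3-methoxy-4-[(triisopropylsilyl)oxy]benzyl}tetrahydrofuran-3-yl]methanone
Product: 14 (S)-{4-[(tert-butyldimethylsilyl)oxy]-3,5-dimethoxyphenyl}[(3R,4R)-4-{3-methoxy-4-[(triisopropylsilyl)oxy]benzyl}tetrahydrofuran-3-yl]methanol
Conditions: LiBH(s-Bu)3 (1.5 equiv), THF, −78 °C; then H2O
Reagents that add atoms: none
Why: Felkin–Anh reduction of an α-chiral aryl ketone: with the branched ring carbon C4 antiperiplanar to the incoming bulky hydride, attack past the C3 hydrogen should give the 7S carbinol (substrate-controlled 1,2-induction).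

Step 9
Reactants: 14 (S)-{4-[(tert-butyldimethylsilyl)oxy]-3,5-dimethoxyphenyl}[(3R,4R)-4-{3-methoxy-4-[(triisopropylsilyl)oxy]benzyl}tetrahydrofuran-3-yl]methanol
Product: 15 (S)-(4-hydroxy-3,5-dimethoxyphenyl)[(3R,4R)-4-(4-hydroxy-3-methoxybenzyl)tetrahydrofuran-3-yl]methanol (target)
Conditions: Bu4NF (2.4 equiv), AcOH (2.4 equiv), THF, 0 °C
Reagents that add atoms: none
Why: Fluoride cleaves both aryl silyl ethers, and the acetic acid buffer keeps the freed para-hydroxybenzylic alcohol from base-induced quinone methide formation, so no stereocentre is touched.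

## Compound list

1 | 2-methoxy-4-vinylphenol | C=Cc1ccc(O)c(OC)c1 | starting material
2 | triisopropyl(2-methoxy-4-vinylphenoxy)silane | C=Cc1ccc(O[Si](C(C)C)(C(C)C)C(C)C)c(OC)c1 | intermediate
3 | 3-(allyloxy)propanenitrile | C=CCOCCC#N | starting material
4 | 3-{[(2E)-3-{3-methoxy-4-[(triisopropylsilyl)oxy]phenyl}prop-2-en-1-yl]oxy}propanenitrile | N#CCCOC/C=C/c1ccc(O[Si](C(C)C)(C(C)C)C(C)C)c(OC)c1 | intermediate
5 | N-(diisobutylaluminio)imine of aldehyde 6 (not isolated) | CC(C)C[Al](CC(C)C)N=CCCOC/C=C/c1ccc(O[Si](C(C)C)(C(C)C)C(C)C)c(OC)c1 | intermediate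
6 | 3-{[(2E)-3-{3-methoxy-4-[(triisopropylsilyl)oxy]phenyl}prop-2-en-1-yl]oxy}propanal | O=CCCOC/C=C/c1ccc(O[Si](C(C)C)(C(C)C)C(C)C)c(OC)c1 | intermediate
7 | E-enamine of 6 with (2R,5R)-5-benzyl-2-tert-butyl-3-methylimidazolidin-4-one (not isolated) | CN1C(=O)[C@@H](Cc2ccccc2)N(/C=C/COC/C=C/c2ccc(O[Si](C(C)C)(C(C)C)C(C)C)c(OC)c2)[C@H]1C(C)(C)C | intermediate
8 | (3R,4R)-4-{3-methoxy-4-[(triisopropylsilyl)oxy]benzyl}tetrahydrofuran-3-carbaldehyde | COc1cc(C[C@H]2COC[C@@H]2C=O)ccc1O[Si](C(C)C)(C(C)C)C(C)C | intermediate
9 | 4-bromo-2,6-dimethoxyphenol | COc1cc(Br)cc(OC)c1O | starting material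
10 | (4-bromo-2,6-dimethoxyphenoxy)(tert-butyl)dimethylsilane | COc1cc(Br)cc(OC)c1O[Si](C)(C)C(C)(C)C | intermediate
11 | {4-[(tert-butyldimethylsilyl)oxy]-3,5-dimethoxyphenyl}lithium (not isolated) | [Li]c1cc(OC)c(O[Si](C)(C)C(C)(C)C)c(OC)c1 | intermediate
12 | {4-[(tert-butyldimethylsilyl)oxy]-3,5-dimethoxyphenyl}[(3R,4R)-4-{3-methoxy-4-[(triisopropylsilyl)oxy]benzyl}tetrahydrofuran-3-yl]methanol, mixture of carbinol epimers | COc1cc(C[C@H]2COC[C@@H]2C(O)c2cc(OC)c(O[Si](C)(C)C(C)(C)C)c(OC)c2)ccc1O[Si](C(C)C)(C(C)C)C(C)C | intermediate
13 | {4-[(tert-butyldimethylsilyl)oxy]-3,5-dimethoxyphenyl}[(3R,4R)-4-{3-methoxy-4-[(triisopropylsilyl)oxy]benzyl}tetrahydrofuran-3-yl]methanone | COc1cc(C[C@H]2COC[C@@H]2C(=O)c2cc(OC)c(O[Si](C)(C)C(C)(C)C)c(OC)c2)ccc1O[Si](C(C)C)(C(C)C)C(C)C | intermediate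
14 | (S)-{4-[(tert-butyldimethylsilyl)oxy]-3,5-dimethoxyphenyl}[(3R,4R)-4-{3-methoxy-4-[(triisopropylsilyl)oxy]benzyl}tetrahydrofuran-3-yl]methanol | COc1cc(C[C@H]2COC[C@@H]2[C@H](O)c2cc(OC)c(O[Si](C)(C)C(C)(C)C)c(OC)c2)ccc1O[Si](C(C)C)(C(C)C)C(C)C | intermediate
15 | (S)-(4-hydroxy-3,5-dimethoxyphenyl)[(3R,4R)-4-(4-hydroxy-3-methoxybenzyl)tetrahydrofuran-3-yl]methanol | COc1cc(C[C@H]2COC[C@@H]2[C@H](O)c2cc(OC)c(O)c(OC)c2)ccc1O | target

## Step count and risks

Total step count: 9. Longest linear sequence: 8 steps (steps 1–4 and 6–9; step 5 prepares the second fragment).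

Steps most likely to fail:

1. Step 4. Two processes threaten it. The enamine or iminium may lose the cinnamyl alkoxide by β-elimination (retro-oxa-Michael) faster than it is oxidised. And if closure is not strongly trans-selective, epimerisation of the cis aldehyde at C3 would lead into the enantiomeric trans series, because C4 cannot be corrected afterwards; any cis aldehyde must therefore be removed, not equilibrated.
 Fallback, setting out from 2 and coming back at 8: cross-metathesis of 2 with allyl glycidyl ether (same ruthenium catalyst) should give 2-({[(2E)-3-{3-methoxy-4-[(triisopropylsilyl)oxy]phenyl}prop-2-en-1-yl]oxy}methyl)oxirane F1. Cp2TiCl, generated from Cp2TiCl2 and Zn dust in THF (trivalent titanium), opens the epoxide to the secondary β-titanoxy radical, which closes 5-exo onto the styrene. After reduction of the benzylic radical and acidic work-up this should give racemic trans-(4-{3-methoxy-4-[(triisopropylsilyl)oxy]benzyl}tetrahydrofuran-3-yl)methanol F2, the cis isomer being removed by chromatography. Preparative chromatography on a chiral stationary phase separates the enantiomers and provides [(3S,4R)-4-{3-methoxy-4-[(triisopropylsilyl)oxy]benzyl}tetrahydrofuran-3-yl]methanol F3. Dess–Martin oxidation of F3 returns to 8. This route gives up catalytic enantiocontrol for a resolution.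

2. Step 8. Hydride delivery may show poor facial discrimination, because the two ring carbons flanking C3 differ only moderately in size, and the basic borohydride may enolise the ketone.
 Fallback, setting out from 13 and coming back at 14: the stereocentre is set under catalyst control instead of substrate control, by Corey–Bakshi–Shibata reduction with the (R)-Me-CBS oxazaborolidine (20 mol %) and BH3·SMe2 in THF at −20 °C. By the acetophenone model the aryl group is the large substituent, and the R catalyst should give the 7S alcohol, matched with the Felkin preference. No new compound is involved.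

3. Step 2. Cross-metathesis may be eroded by statistical homodimerisation (stilbene formation) and by ruthenium hydride-induced migration of the allyl ether double bond to the enol ether.
 Fallback, setting out from 2 and coming back at 4: Vilsmeier–Haack formylation of the styrene (POCl3, DMF; then aq. NaOAc) should give (2E)-3-{3-methoxy-4-[(triisopropylsilyl)oxy]phenyl}prop-2-enal F4. 1,2-Reduction (NaBH4, CeCl3·7H2O, MeOH, 0 °C) gives (2E)-3-{3-methoxy-4-[(triisopropylsilyl)oxy]phenyl}prop-2-en-1-ol F5. Base-catalysed cyanoethylation of F5 (acrylonitrile, t-BuOK 5 mol %, THF, 0 °C) forms the ether C–O bond and delivers 4.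

Further compounds
F1 | step 4 | 2-({[(2E)-3-{3-methoxy-4-[(triisopropylsilyl)oxy]phenyl}prop-2-en-1-yl]oxy}methyl)oxirane (racemic) | COc1cc(/C=C/COCC2CO2)ccc1O[Si](C(C)C)(C(C)C)C(C)C
F2 | step 4 | racemic trans-(4-{3-methoxy-4-[(triisopropylsilyl)oxy]benzyl}tetrahydrofuran-3-yl)methanol (both enantiomers) | COc1cc(C[C@H]2COC[C@@H]2CO)ccc1O[Si](C(C)C)(C(C)C)C(C)C.COc1cc(C[C@@H]2COC[C@H]2CO)ccc1O[Si](C(C)C)(C(C)C)C(C)C
F3 | step 4 | [(3S,4R)-4-{3-methoxy-4-[(triisopropylsilyl)oxy]benzyl}tetrahydrofuran-3-yl]methanol | COc1cc(C[C@H]2COC[C@@H]2CO)ccc1O[Si](C(C)C)(C(C)C)C(C)C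
F0 | step 8 | none | none
F4 | step 2 | (2E)-3-{3-methoxy-4-[(triisopropylsilyl)oxy]phenyl}prop-2-enal | COc1cc(/C=C/C=O)ccc1O[Si](C(C)C)(C(C)C)C(C)C
F5 | step 2 | (2E)-3-{3-methoxy-4-[(triisopropylsilyl)oxy]phenyl}prop-2-en-1-ol | COc1cc(/C=C/CO)ccc1O[Si](C(C)C)(C(C)C)C(C)C
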